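**Plan**

- Retrosynthesis: the C6–O lactone bond is cut first (it is re-formed with inversion by amide participation), then the C4–C5 epoxide oxygen, the C11=C13 methylene, the C4=C5 ring bond (metathesis) and the C8 ester. The core is then cut at C7–C11 together with a temporary C8–C12 bond (a ketene across an enol ether), at C7–O (alkynol cyclisation), at C8–C9 (alkyne plus epoxide) and at C1–C2 (Grignard).
- Forward order: open chain C1–C10 → oxolane ring as its 2,3-dihydrofuran → cyclobutanone → cis-fused lactone on O8 → amide carrying the C8 methacrylate → ten-membered ring → methylene → epoxide → spirolactone on O6.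
- Enabling feature: C7 is both the ether carbon of the oxolane ring (O, C7, C8, C9, C10) and the β-carbon of the γ-lactone (bonded to C11), and its neighbour C8 bears oxygen cis to C11. The unit C11–C12 therefore maps onto a ketene laid across the enol ether C7=C8, and Baeyer–Villiger insertion into the temporary C8–C12 bond delivers O8.
- Stereochemistry: C10 comes from methyl (R)-2-methylglycidate. C6 is entered as S by kinetic resolution so that it steers the cycloaddition (C7, C8) and the epoxidation (C4, C5), and it is inverted to R in the last step. The Z olefin follows from the bridged ring.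

Key step: step 7

Remark: germacrane numbering is used throughout (C1 ketone, C4–C5 epoxide, C6 lactone oxygen, C7 spiro ether carbon, C8 ester, C10 methyl-bearing ether carbon, C11–C13 methylene lactone); compounds 1, 4 and 8 are taken as commercial.

**Route**

Step 1
Reactants: 1 rac-pent-1-en-4-yn-3-ol
Product: 2 (S)-pent-1-en-4-yn-3-ol
Conditions: Ti(OiPr)4, L-(+)-diisopropyl tartrate, t-BuOOH (0.6 equiv), 4 Å MS, CH2Cl2, −20 °C
Reagents that add atoms: none
Why: Sharpless kinetic resolution, in which the L-(+)-tartrate titanium complex should epoxidise the R carbinol much faster, so that the S alcohol is recovered.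

Step 2
Reactants: 2 (S)-pent-1-en-4-yn-3-ol
Product: 3 (S)-tert-butyldimethyl(pent-1-en-4-yn-3-yloxy)silane
Conditions: TBSCl, imidazole, DMF, 0 °C to rt
Reagents that add atoms: tert-butyldimethylsilyl chloride, CC(C)(C)[Si](C)(C)Cl
Why: Standard imidazole-promoted O-silylation, which leaves the stereocentre untouched.

Step 3
Reactants: 3 silyl ether; 4 methyl (R)-2-methyloxirane-2-carboxylate
Product: 6 hydroxy ester, via lithium acetylide 5 (not isolated)
Conditions: n-BuLi, THF, −78 °C; BF3·OEt2; then 4, −78 °C
Reagents that add atoms: none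
Why: Yamaguchi–Hirao alkynylation, in which the BF3-activated epoxide is opened by the alkynyllithium at its unsubstituted CH2 carbon (SN2), so the quaternary C10 centre of 4 is carried over unchanged and the ester is spared at −78 °C.

Step 4
Reactants: 6 hydroxy ester
Product: 7 Weinreb amide
Conditions: MeNH(OMe)·HCl, Me3Al, CH2Cl2, 0 °C to rt
Reagents that add atoms: N,O-dimethylhydroxylamine hydrochloride, CNOC.Cl
Why: Weinreb amide formation by aluminium amide aminolysis, which converts even a hindered α-hydroxy ester.

Step 5
Reactants: 7 Weinreb amide; 8 4-bromo-2-methylbut-1-ene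
Product: 10 hydroxy ketone, via Grignard reagent 9 (not isolated)
Conditions: 8, Mg, THF, rt; then 7, THF, 0 °C; aq. NH4Cl
Reagents that add atoms: none
Why: Grignard addition to a Weinreb amide stops at the ketone because the magnesium chelate survives until work-up; one further equivalent of 9 is spent on the tertiary O–H.

Step 6
Reactants: 10 hydroxy ketone
Product: 11 2,3-dihydrofuran
Conditions: Ph3PAuCl (2 mol%), AgOTf (2 mol%), 4 Å MS, toluene, 0 °C to rt
Reagents that add atoms: none
Why: Monovalent-gold-catalysed 5-endo-dig hydroalkoxylation of a homopropargylic alcohol, in which the tertiary hydroxyl adds to C7 of the activated alkyne (the 4-exo mode is strained) and gives the C7=C8 enol ether.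

Step 7
Reactants: 11 2,3-dihydrofuran
Product: 12 cis-fused dichlorocyclobutanone
Conditions: Cl3CCOCl, Zn–Cu couple, Et2O/DME, 0 °C to rt, slow addition
Reagents that add atoms: trichloroacetyl chloride, ClC(=O)C(Cl)(Cl)Cl
Why: Dichloroketene, made in the flask, should add to the enol ether in an asynchronous concerted (2+2) cycloaddition in which its electrophilic carbonyl carbon (C12) bonds to the nucleophilic C8 and its CCl2 terminus (C11) to the oxygen-bearing C7, the regiochemistry being fixed by the polarisation O–C7=C8; the closest known reaction type is the cycloaddition of dichloroketene to 2,3-dihydrofurans and glycals. The four-membered ring is closed by the two new bonds C7–C11 and C8–C12, suprafacially on the dihydrofuran, hence with a cis ring fusion, and the C8–C12 bond is a temporary one that step 8 turns into C8–O. The new stereocentres C7 and C8 are set together: the ketene should approach the flat dihydrofuran on the face that carries the C10 methyl group, away from the C10 acyl chain. The 6S centre reinforces this, because in the preferred arrangement its silyloxy group lies in the plane beside C8 and its vinyl group points away from the reagent. The step needs chemoselectivity for the enol ether over the vinyl and isopropenyl groups, which the far higher nucleophilicity of the enol ether should secure when the ketene is generated slowly; the ketone and silyl ether are inert. DME binds the ZnCl2 formed, so the acid-labile enol ether should survive.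

Step 8
Reactants: 12 dichlorocyclobutanone
Product: 13 cis-fused dichlorolactone
Conditions: 30% aq. H2O2, AcOH, 0 °C
Reagents that add atoms: hydrogen peroxide, OO
Why: Baeyer–Villiger oxidation driven by release of cyclobutanone strain, in which the non-chlorinated ring-fusion carbon C8 migrates with retention so that O8 ends up cis to C11, while the unstrained C1 ketone and the alkenes should not react under these conditions.

Step 9
Reactants: 13 dichlorolactone
Product: 14 hydroxy amide
Conditions: Me2NH (2 M in THF), 0 °C to rt
Reagents that add atoms: dimethylamine, CNC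
Why: Aminolysis of a lactone made strongly electrophilic by its two α-chlorines (no α-hydrogen, so no elimination), which frees the C8 hydroxyl and stores C12 as a tertiary amide.

Step 10
Reactants: 14 hydroxy amide
Product: 15 methacrylate
Conditions: methacryloyl chloride, Et3N, DMAP (cat.), CH2Cl2, 0 °C to rt
Reagents that add atoms: methacryloyl chloride, C=C(C)C(Cl)=O
Why: DMAP-catalysed O-acylation of the only free hydroxyl (C8–OH), with retention.

Step 11
Reactants: 15 methacrylate
Product: 16 ring-closed dichloroamide
Conditions: second-generation Hoveyda–Grubbs catalyst RuCl2(H2IMes)(=CH-C6H4-2-OiPr) (10 mol%), 1,4-benzoquinone, toluene (1 mM), 80 °C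
Reagents that add atoms: none
Why: Ring-closing olefin metathesis between the C6 vinyl group and the isopropenyl terminus, both held on the same face of the oxolane ring; the bridged ten-membered ring should accept only the Z trisubstituted olefin, and the methacrylate is a poor partner for the ruthenium carbene.

Step 12
Reactants: 16 ring-closed dichloroamide
Product: 18 α-methylene amide, via chromium aldolate 17 (not isolated)
Conditions: CrCl2 (6 equiv), LiI (cat.), CH2O (THF solution from cracked paraformaldehyde), THF, 0 °C to rt
Reagents that add atoms: formaldehyde, C=O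
Why: Proposed new method: two equivalents of divalent chromium should reduce one C–Cl bond to a trivalent chromium enolate that adds to formaldehyde (Reformatsky-type aldol), and two more should reduce the second C–Cl bond of aldolate 17, after which β-elimination of the chromium alkoxide gives the alkene, which can only be exocyclic because C7 is quaternary; the closest known reaction type is the divalent-chromium-promoted condensation of α,α-dihalo esters and amides with aldehydes to α,β-unsaturated esters and amides, not yet shown for an α-branched dichloroamide with formaldehyde next to a β-ether oxygen.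

Step 13
Reactants: 18 α-methylene amide
Product: 19 epoxide
Conditions: dimethyldioxirane (acetone solution), CH2Cl2, −20 °C
Reagents that add atoms: dimethyldioxirane, CC1(C)OO1
Why: Electrophilic epoxidation of the only electron-rich olefin, expected on the face away from the quaternary C7 with the bulky 6S silyloxy group turned outward, that is trans to the silyloxy group as in epoxidations of medium-ring cycloalkenyl ethers, which sets C4 (R) and C5 (S).

Step 14
Reactants: 19 epoxide
Product: 20 epoxy alcohol
Conditions: Bu4NF, AcOH, THF, 0 °C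
Reagents that add atoms: none
Why: Fluoride-mediated desilylation, buffered with acetic acid so that neither Payne rearrangement of the neighbouring epoxide nor migration of the C8 methacrylate should set in.

Step 15
Reactants: 20 epoxy alcohol
Product: 23 CNP0241021.1, via mesylate 21 (not isolated), via iminium lactone 22 (not isolated)
Conditions: MsCl, Et3N, CH2Cl2, −10 °C; then MeCN/pH 7 phosphate buffer, 50 °C
Reagents that add atoms: water, O
Why: Amide-participated lactonisation (as in halolactonisations of N,N-dialkylamides), in which the amide oxygen displaces the C6 mesylate from the rear in a 5-exo-tet SN2 reaction, inverting C6 to R and placing the ring oxygen cis to the epoxide, and the iminium ether is then hydrolysed at neutral pH to the γ-lactone with loss of dimethylamine.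

**Compound list**

1 | rac-pent-1-en-4-yn-3-ol | C#CC(O)C=C | starting material
2 | (S)-pent-1-en-4-yn-3-ol | C#C[C@@H](O)C=C | intermediate
3 | (S)-tert-butyldimethyl(pent-1-en-4-yn-3-yloxy)silane | C#C[C@@H](O[Si](C)(C)C(C)(C)C)C=C | intermediate
4 | methyl (R)-2-methyloxirane-2-carboxylate | COC(=O)[C@@]1(C)CO1 | starting material
5 | lithium acetylide of 3 | [Li]C#C[C@@H](O[Si](C)(C)C(C)(C)C)C=C | intermediate (not isolated)
6 | methyl (2R,6S)-6-[(tert-butyldimethylsilyl)oxy]-2-hydroxy-2-methyloct-7-en-4-ynoate | COC(=O)[C@](C)(O)CC#C[C@@H](O[Si](C)(C)C(C)(C)C)C=C | intermediate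
7 | (2R,6S)-6-[(tert-butyldimethylsilyl)oxy]-2-hydroxy-N-methoxy-N,2-dimethyloct-7-en-4-ynamide | CON(C)C(=O)[C@](C)(O)CC#C[C@@H](O[Si](C)(C)C(C)(C)C)C=C | intermediate
8 | 4-bromo-2-methylbut-1-ene | C=C(C)CCBr | starting material
9 | (3-methylbut-3-en-1-yl)magnesium bromide | C=C(C)CC[Mg]Br | intermediate (not isolated)
10 | (6R,10S)-10-[(tert-butyldimethylsilyl)oxy]-6-hydroxy-2,6-dimethyldodeca-1,11-dien-8-yn-5-one | C=C(C)CCC(=O)[C@](C)(O)CC#C[C@@H](O[Si](C)(C)C(C)(C)C)C=C | intermediate
11 | 1-[(2R)-5-[(1S)-1-[(tert-butyldimethylsilyl)oxy]prop-2-en-1-yl]-2-methyl-2,3-dihydrofuran-2-yl]-4-methylpent-4-en-1-one | C=C(C)CCC(=O)[C@@]1(C)CC=C(O1)[C@@H](O[Si](C)(C)C(C)(C)C)C=C | intermediate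
12 | cis-fused 7,7-dichloro-1-[(1S)-1-[(tert-butyldimethylsilyl)oxy]prop-2-en-1-yl]-3-methyl-3-(4-methylpent-4-enoyl)-2-oxabicyclo[3.2.0]heptan-6-one (C7, C8, C10 configured as in the target; C6 S) | C=C(C)CCC(=O)[C@@]1(C)C[C@@H]2C(=O)C(Cl)(Cl)[C@@]2(O1)[C@@H](O[Si](C)(C)C(C)(C)C)C=C | intermediate
13 | cis-fused 3,3-dichloro-3a-[(1S)-1-[(tert-butyldimethylsilyl)oxy]prop-2-en-1-yl]-5-methyl-5-(4-methylpent-4-enoyl)tetrahydrofuro[3,2-b]furan-2(3H)-one (C7, C8, C10 as in the target) | C=C(C)CCC(=O)[C@@]1(C)C[C@@H]2OC(=O)C(Cl)(Cl)[C@@]2(O1)[C@@H](O[Si](C)(C)C(C)(C)C)C=C | intermediate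
14 | 2,2-dichloro-2-[2-[(1S)-1-[(tert-butyldimethylsilyl)oxy]prop-2-en-1-yl]-3-hydroxy-5-methyl-5-(4-methylpent-4-enoyl)oxolan-2-yl]-N,N-dimethylacetamide (C7, C8, C10 as in the target) | C=C(C)CCC(=O)[C@@]1(C)C[C@H](O)[C@@](O1)(C(Cl)(Cl)C(=O)N(C)C)[C@@H](O[Si](C)(C)C(C)(C)C)C=C | intermediate
15 | C8 2-methylprop-2-enoate of 14 | C=C(C)CCC(=O)[C@@]1(C)C[C@H](OC(=O)C(C)=C)[C@@](O1)(C(Cl)(Cl)C(=O)N(C)C)[C@@H](O[Si](C)(C)C(C)(C)C)C=C | intermediate
16 | (3Z)-2-[(tert-butyldimethylsilyl)oxy]-1-[1,1-dichloro-2-(dimethylamino)-2-oxoethyl]-4,8-dimethyl-7-oxo-11-oxabicyclo[6.2.1]undec-3-en-10-yl 2-methylprop-2-enoate (C6 S; C7, C8, C10 as in the target) | C=C(C)C(=O)O[C@H]1C[C@@]2(C)O[C@]1(C(Cl)(Cl)C(=O)N(C)C)[C@@H](O[Si](C)(C)C(C)(C)C)/C=C(C)\CCC2=O | intermediate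
17 | chromium aldolate of 16 (C11 bearing Cl and CH2OCrCl2) | C=C(C)C(=O)O[C@H]1C[C@@]2(C)O[C@]1(C(Cl)(CO[Cr](Cl)Cl)C(=O)N(C)C)[C@@H](O[Si](C)(C)C(C)(C)C)/C=C(C)\CCC2=O | intermediate (not isolated)
18 | (3Z)-2-[(tert-butyldimethylsilyl)oxy]-1-[3-(dimethylamino)-3-oxoprop-1-en-2-yl]-4,8-dimethyl-7-oxo-11-oxabicyclo[6.2.1]undec-3-en-10-yl 2-methylprop-2-enoate (C6 S; C7, C8, C10 as in the target) | C=C(C)C(=O)O[C@H]1C[C@@]2(C)O[C@]1(C(=C)C(=O)N(C)C)[C@@H](O[Si](C)(C)C(C)(C)C)/C=C(C)\CCC2=O | intermediate
19 | (4R,5S)-4,5-epoxide of 18, trans to the 6S silyloxy group | C=C(C)C(=O)O[C@H]1C[C@@]2(C)O[C@]1(C(=C)C(=O)N(C)C)[C@@H](O[Si](C)(C)C(C)(C)C)[C@@H]1O[C@]1(C)CCC2=O | intermediate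
20 | 6S alcohol obtained from 19 | C=C(C)C(=O)O[C@H]1C[C@@]2(C)O[C@]1(C(=C)C(=O)N(C)C)[C@@H](O)[C@@H]1O[C@]1(C)CCC2=O | intermediate
21 | C6 methanesulfonate of 20 | C=C(C)C(=O)O[C@H]1C[C@@]2(C)O[C@]1(C(=C)C(=O)N(C)C)[C@@H](OS(C)(=O)=O)[C@@H]1O[C@]1(C)CCC2=O | intermediate (not isolated)
22 | N,N-dimethyliminium lactone methanesulfonate (C6 R) | C=C(C)C(=O)O[C@H]1C[C@@]2(C)O[C@@]13C(=C)C(=[N+](C)C)O[C@@H]3[C@@H]1O[C@]1(C)CCC2=O.CS(=O)(=O)[O-] | intermediate (not isolated)
23 | CNP0241021.1, (4R,5S,6R,7S,8S,10R)-4,5:7,10-diepoxy-1-oxogermacr-11(13)-en-12,6-olide 8-(2-methylprop-2-enoate) | C=C(C)C(=O)O[C@H]1C[C@@]2(C)O[C@@]13C(=C)C(=O)O[C@@H]3[C@@H]1O[C@]1(C)CCC2=O | target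

**Step count and risks**

Total step count: 15. Longest linear sequence: 15 steps (1 to 23); 4 and 8 enter as commercial building blocks.

Steps most likely to fail:

1. Step 12 (proposed new method). The chromium enolate may expel the β ether oxygen and open the oxolane ring, or the sequence may stall after the first reduction. The fallback uses known chemistry and sets out from 16. Radical reduction with Bu3SnH (1 equiv) and Et3B in toluene at −20 °C should remove one chlorine and give the monochloroamide F1. A Reformatsky reaction of this with activated Zn and formaldehyde in THF should give the hydroxymethyl amide F2. Mesylation (MsCl, Et3N) followed by DBU-induced elimination, which can only form the exocyclic olefin, returns to the route at 18.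

2. Step 11. Ring closure may be too slow at the hindered vinyl group, so that oligomerisation or capture of the carbene by the methacrylate takes over. The fallback moves the ring closure onto the rigid bicyclic lactone, which holds both side chains on one face and carries no acrylic olefin. It sets out from 13: metathesis with the same second-generation Hoveyda–Grubbs catalyst at high dilution should give the ring-closed lactone F3; aminolysis with Me2NH gives the ring-closed hydroxy amide F4; acylation with methacryloyl chloride, Et3N and DMAP returns to the route at 16.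

3. Step 15. Elimination, epoxide migration or ionisation may outrun the SN2 displacement at the hindered C6. The fallback inverts C6 by oxidation and reduction instead, and sets out from 20. Dess–Martin oxidation should give the epoxy ketone F5. Reduction with Zn(BH4)2 in Et2O at −20 °C, under chelation between the ketone and epoxide oxygens, should give the 6R epoxy alcohol F6; the chelating epoxy ketone is expected to react ahead of the hindered C1 ketone. Acid-catalysed N-to-O acyl transfer (PPTS, toluene, 50 °C) then closes the lactone with retention and arrives at 23.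

Further compounds
F1 | step 12 | 11-monochloro analogue of 16 (mixture at C11) | C=C(C)C(=O)O[C@H]1C[C@@]2(C)O[C@]1(C(Cl)C(=O)N(C)C)[C@@H](O[Si](C)(C)C(C)(C)C)/C=C(C)\CCC2=O
F2 | step 12 | 11-(hydroxymethyl) amide (mixture at C11) | C=C(C)C(=O)O[C@H]1C[C@@]2(C)O[C@]1(C(CO)C(=O)N(C)C)[C@@H](O[Si](C)(C)C(C)(C)C)/C=C(C)\CCC2=O
F3 | step 11 | ring-closed (Z) analogue of dichlorolactone 13 | O=C1O[C@H]2C[C@@]3(C)O[C@]2(C1(Cl)Cl)[C@@H](O[Si](C)(C)C(C)(C)C)/C=C(C)\CCC3=O
F4 | step 11 | ring-closed (Z) analogue of hydroxy amide 14 | O[C@H]1C[C@@]2(C)O[C@]1(C(Cl)(Cl)C(=O)N(C)C)[C@@H](O[Si](C)(C)C(C)(C)C)/C=C(C)\CCC2=O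
F5 | step 15 | 6-oxo epoxy amide | C=C(C)C(=O)O[C@H]1C[C@@]2(C)O[C@]1(C(=C)C(=O)N(C)C)C(=O)[C@@H]1O[C@]1(C)CCC2=O
F6 | step 15 | 6R epoxy alcohol (C6 epimer of 20) | C=C(C)C(=O)O[C@H]1C[C@@]2(C)O[C@]1(C(=C)C(=O)N(C)C)[C@H](O)[C@@H]1O[C@]1(C)CCC2=O
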